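**Plan**

- Retrosynthesis: the C6–CH2–C3' bridge is cut first (chromene 15, pyranone 20 and one carbon). The pyran ring is then cut at O1–C2 and at both C2–CH3 bonds, which leads back to a coumarin. Last, the C8–C(=O) bond and the lactone ring are cut, leaving phloroglucinol.
- Enabling feature: the ring O1–C2(CH3)2–C3=C4 is a coumarin lactone whose carbonyl carbon C2 has become the gem-dimethyl carbon and whose ring oxygen is O1. The acyl group sits at C8, between O1 and the 7-OH, the carbon at which 5,7-dihydroxycoumarin is acylated.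
- Forward: the lactone ring is fused to phloroglucinol, C8 is acylated, and the ketone is masked as a silylated carbinol. Two MeLi additions and a cyclodehydration turn the lactone ring into the 2,2-dimethylpyran ring, and the ketone is then restored.
- The 4-hydroxy-2-pyranone ring is made separately from pentan-3-one and malonyl dichloride and is joined to C6 in the last step through a Mannich-derived methylene.
- Stereochemistry: the only stereocentre, (S) in the 2-methylbutanoyl group, comes from (S)-2-methylbutanoic acid. It is never next to a carbonyl group while strong base is present.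

Key step: step 6

Remark: the carbinol carbon formed in step 4 is carried as a mixture of both epimers, because step 8 returns it to the ketone; it bears no descriptor in the SMILES.

**Route**

Step 1
Reactants: 1 phloroglucinol; 2 ethyl propiolate
Product: 3 5,7-dihydroxy-2H-chromen-2-one
Conditions: ZnCl2 (1 equiv), dioxane, 100 °C
Reagents that add atoms: none
Why: Pechmann-type coumarin synthesis in which the ZnCl2-activated propiolate alkylates a ring carbon of the threefold-symmetric phenol and the cis-cinnamate so formed lactonises on the neighbouring hydroxyl, so only one coumarin can arise.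

Step 2
Reactants: 3 5,7-dihydroxy-2H-chromen-2-one; 4 (2S)-2-methylbutanoic acid
Product: 6 5,7-dihydroxy-8-[(2S)-2-methylbutanoyl]-2H-chromen-2-one, via (2S)-2-methylbutanoyl chloride 5 (not isolated)
Conditions: 4, (COCl)2, cat. N,N-dimethylformamide, CH2Cl2, 0 °C → rt, evaporate; then 3, AlCl3 (4 equiv), PhNO2, rt → 50 °C; aq. HCl
Reagents that add atoms: none
Why: Friedel–Crafts acylation, which in 5,7-dihydroxycoumarins is known to favour C8 (ortho to the 7-OH and to O1, para to the 5-OH) and gives a ketone chelated to the 7-oxygen; the existing (S) centre should survive because the hindered, chelated aryl ketone enolises only slowly at this temperature.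

Step 3
Reactants: 6 5,7-dihydroxy-8-[(2S)-2-methylbutanoyl]-2H-chromen-2-one
Product: 7 5,7-bis(methoxymethoxy)-8-[(2S)-2-methylbutanoyl]-2H-chromen-2-one
Conditions: MOMCl (4 equiv), iPr2NEt, Bu4NI (cat.), CH2Cl2, 0 → 40 °C
Reagents that add atoms: chloromethyl methyl ether (MOMCl), COCCl
Why: O-alkylation of both acidic coumarin phenols to methoxymethyl acetals under an amine base too weak to enolise the ketone, so the α-stereocentre is untouched.

Step 4
Reactants: 7 5,7-bis(methoxymethoxy)-8-[(2S)-2-methylbutanoyl]-2H-chromen-2-one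
Product: 8 8-[(2S)-1-hydroxy-2-methylbutyl]-5,7-bis(methoxymethoxy)-2H-chromen-2-one (both carbinol epimers)
Conditions: NaBH4, CeCl3·7H2O, MeOH, −20 → 0 °C
Reagents that add atoms: none
Why: Luche reduction delivers hydride 1,2 to the aryl ketone and spares the unsaturated lactone; the new carbinol centre is formed without control on purpose, since it is oxidised again in step 8.

Step 5
Reactants: 8 8-[(2S)-1-hydroxy-2-methylbutyl]-5,7-bis(methoxymethoxy)-2H-chromen-2-one
Product: 9 8-{(2S)-1-[(tert-butyldimethylsilyl)oxy]-2-methylbutyl}-5,7-bis(methoxymethoxy)-2H-chromen-2-one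
Conditions: TBSOTf (1.3 equiv), 2,6-lutidine, CH2Cl2, −78 → −40 °C
Reagents that add atoms: tert-butyldimethylsilyl trifluoromethanesulfonate (TBSOTf), CC(C)(C)[Si](C)(C)OS(=O)(=O)C(F)(F)F
Why: Silylation of a hindered secondary alcohol with a silyl triflate, run cold and buffered with lutidine so that the benzylic C–O bond does not ionise and the MOM acetals stay in place.

Step 6
Reactants: 9 8-{(2S)-1-[(tert-butyldimethylsilyl)oxy]-2-methylbutyl}-5,7-bis(methoxymethoxy)-2H-chromen-2-one
Product: 12 8-{(2S)-1-[(tert-butyldimethylsilyl)oxy]-2-methylbutyl}-5,7-bis(methoxymethoxy)-2,2-dimethyl-2H-chromene, via Z-enone phenol 10 (not isolated), via Z-allylic diol 11 (not isolated)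
Conditions: MeLi (4 equiv), THF, −78 → 0 °C; sat. aq. NH4Cl; then pyridinium p-toluenesulfonate (cat.), CH2Cl2, 0 °C → rt
Reagents that add atoms: methyllithium (MeLi), [Li]C
Why: The first MeLi adds to the lactone carbonyl C2 and the tetrahedral alkoxide opens to the phenoxide of Z-enone 10; the second MeLi adds 1,2 to that methyl ketone, so that the quench gives tertiary Z-allylic alcohol 11 with both C2–CH3 bonds made. The mild acid then ionises the tertiary allylic alcohol to an allyl cation, which is the protonated form of an ortho-quinone methide, and the phenol oxygen closes the six-membered pyran ring at the gem-dimethyl carbon (O1–C2) by oxa-6π electrocyclisation or, equivalently, by direct capture of the cation. The closest known reaction type is the conversion of coumarins into 2,2-dimethyl-2H-chromenes with excess methyl Grignard reagent or methyllithium followed by cyclodehydration. No stereocentre is formed, and the (S) centre lies next to a silyloxy carbon and not a carbonyl, so MeLi cannot epimerise it. The step needs carbonyl addition in preference to conjugate addition, which the hard organolithium at low temperature and the 5-OMOM group peri to C4 should secure; the site of closure is fixed because the only free phenol is the former lactone oxygen and the alkene keeps the Z geometry of the coumarin.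

Step 7
Reactants: 12 8-{(2S)-1-[(tert-butyldimethylsilyl)oxy]-2-methylbutyl}-5,7-bis(methoxymethoxy)-2,2-dimethyl-2H-chromene
Product: 13 (2S)-1-[5,7-bis(methoxymethoxy)-2,2-dimethyl-2H-chromen-8-yl]-2-methylbutan-1-ol (both carbinol epimers)
Conditions: Bu4NF, THF, rt → 45 °C
Reagents that add atoms: none
Why: Fluoride-driven desilylation under basic conditions that leave the MOM acetals and the chromene alkene alone.

Step 8
Reactants: 13 (2S)-1-[5,7-bis(methoxymethoxy)-2,2-dimethyl-2H-chromen-8-yl]-2-methylbutan-1-ol
Product: 14 (2S)-1-[5,7-bis(methoxymethoxy)-2,2-dimethyl-2H-chromen-8-yl]-2-methylbutan-1-one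
Conditions: Dess–Martin periodinane, CH2Cl2, 0 °C → rt; aq. NaHCO3/Na2S2O3
Reagents that add atoms: none
Why: Dess–Martin oxidation of the benzylic alcohol under near-neutral, non-enolising conditions, so both epimers converge on one ketone with the neighbouring (S) centre intact.

Step 9
Reactants: 14 (2S)-1-[5,7-bis(methoxymethoxy)-2,2-dimethyl-2H-chromen-8-yl]-2-methylbutan-1-one
Product: 15 (2S)-1-(5,7-dihydroxy-2,2-dimethyl-2H-chromen-8-yl)-2-methylbutan-1-one
Conditions: HCl (3 M aq.), MeOH, rt → 40 °C
Reagents that add atoms: none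
Why: Acid-catalysed acetal exchange removes both MOM groups (the one beside the ketone fastest), and dilute acid near room temperature should spare the chromene alkene and the slowly enolising hindered ketone.

Step 10
Reactants: 16 pentan-3-one
Product: 17 trimethyl(pent-2-en-3-yloxy)silane (E/Z mixture)
Conditions: TMSCl, Et3N, DMF, 80 °C
Reagents that add atoms: chlorotrimethylsilane (TMSCl), C[Si](C)(C)Cl
Why: Enol silylation of a symmetric ketone, which can give only one regioisomer; the alkene geometry is of no consequence.

Step 11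
Reactants: 17 trimethyl(pent-2-en-3-yloxy)silane; 18 malonyl dichloride
Product: 20 6-ethyl-4-hydroxy-5-methyl-2H-pyran-2-one, via 4-methyl-3,5-dioxoheptanoyl chloride 19 (not isolated)
Conditions: Et2O, −78 °C → rt
Reagents that add atoms: none
Why: C-acylation of the silyl enol ether by one acid chloride group gives 19, whose enol oxygen is acylated by the second acid chloride to close the ring, the known 4-hydroxy-2-pyranone synthesis from silyl enol ethers and malonyl dichloride.

Step 12
Reactants: 15 (2S)-1-(5,7-dihydroxy-2,2-dimethyl-2H-chromen-8-yl)-2-methylbutan-1-one; 20 6-ethyl-4-hydroxy-5-methyl-2H-pyran-2-one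
Product: 23 3-({5,7-dihydroxy-2,2-dimethyl-8-[(2S)-2-methylbutanoyl]-2H-chromen-6-yl}methyl)-6-ethyl-4-hydroxy-5-methyl-2H-pyran-2-one, via pyranone Mannich base 21 (not isolated), via 3-methylidene pyrandione 22 (not isolated)
Conditions: 20, CH2=NMe2+ I− (1 equiv), MeCN, rt; then 15, 60 °C
Reagents that add atoms: N,N-dimethylmethyleneiminium iodide, C=[N+](C)C.[I-]
Why: Mannich reaction at C3 of the 4-hydroxypyranone, loss of dimethylamine on warming to the Michael acceptor 22, and Friedel–Crafts-type attack by C6 of 15, the only unsubstituted ring carbon and the one between the two hydroxyls; this Mannich/elimination/alkylation sequence is known for joining acylphloroglucinols to pyranones of this kind.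

**Compound list**

1 | phloroglucinol | Oc1cc(O)cc(O)c1 | starting material
2 | ethyl propiolate | C#CC(=O)OCC | starting material
3 | 5,7-dihydroxy-2H-chromen-2-one | O=c1ccc2c(O)cc(O)cc2o1 | intermediate
4 | (2S)-2-methylbutanoic acid | CC[C@H](C)C(=O)O | starting material
5 | (2S)-2-methylbutanoyl chloride | CC[C@H](C)C(=O)Cl | intermediate (not isolated)
6 | 5,7-dihydroxy-8-[(2S)-2-methylbutanoyl]-2H-chromen-2-one | CC[C@H](C)C(=O)c1c(O)cc(O)c2ccc(=O)oc12 | intermediate
7 | 5,7-bis(methoxymethoxy)-8-[(2S)-2-methylbutanoyl]-2H-chromen-2-one | CC[C@H](C)C(=O)c1c(OCOC)cc(OCOC)c2ccc(=O)oc12 | intermediate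
8 | 8-[(2S)-1-hydroxy-2-methylbutyl]-5,7-bis(methoxymethoxy)-2H-chromen-2-one (both carbinol epimers) | CC[C@H](C)C(O)c1c(OCOC)cc(OCOC)c2ccc(=O)oc12 | intermediate
9 | 8-{(2S)-1-[(tert-butyldimethylsilyl)oxy]-2-methylbutyl}-5,7-bis(methoxymethoxy)-2H-chromen-2-one | CC[C@H](C)C(O[Si](C)(C)C(C)(C)C)c1c(OCOC)cc(OCOC)c2ccc(=O)oc12 | intermediate
10 | (3Z)-4-[3-{(2S)-1-[(tert-butyldimethylsilyl)oxy]-2-methylbutyl}-2-hydroxy-4,6-bis(methoxymethoxy)phenyl]but-3-en-2-one | CC[C@H](C)C(O[Si](C)(C)C(C)(C)C)c1c(OCOC)cc(OCOC)c(/C=C\C(C)=O)c1O | intermediate (not isolated)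
11 | 2-{(2S)-1-[(tert-butyldimethylsilyl)oxy]-2-methylbutyl}-6-[(1Z)-3-hydroxy-3-methylbut-1-en-1-yl]-3,5-bis(methoxymethoxy)phenol | CC[C@H](C)C(O[Si](C)(C)C(C)(C)C)c1c(OCOC)cc(OCOC)c(/C=C\C(C)(C)O)c1O | intermediate (not isolated)
12 | 8-{(2S)-1-[(tert-butyldimethylsilyl)oxy]-2-methylbutyl}-5,7-bis(methoxymethoxy)-2,2-dimethyl-2H-chromene | CC[C@H](C)C(O[Si](C)(C)C(C)(C)C)c1c(OCOC)cc(OCOC)c2C=CC(C)(C)Oc12 | intermediate
13 | (2S)-1-[5,7-bis(methoxymethoxy)-2,2-dimethyl-2H-chromen-8-yl]-2-methylbutan-1-ol (both carbinol epimers) | CC[C@H](C)C(O)c1c(OCOC)cc(OCOC)c2C=CC(C)(C)Oc12 | intermediate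
14 | (2S)-1-[5,7-bis(methoxymethoxy)-2,2-dimethyl-2H-chromen-8-yl]-2-methylbutan-1-one | CC[C@H](C)C(=O)c1c(OCOC)cc(OCOC)c2C=CC(C)(C)Oc12 | intermediate
15 | (2S)-1-(5,7-dihydroxy-2,2-dimethyl-2H-chromen-8-yl)-2-methylbutan-1-one | CC[C@H](C)C(=O)c1c(O)cc(O)c2C=CC(C)(C)Oc12 | intermediate
16 | pentan-3-one | CCC(=O)CC | starting material
17 | trimethyl(pent-2-en-3-yloxy)silane (E/Z mixture) | CC=C(CC)O[Si](C)(C)C | intermediate
18 | malonyl dichloride | O=C(Cl)CC(=O)Cl | starting material
19 | 4-methyl-3,5-dioxoheptanoyl chloride | CCC(=O)C(C)C(=O)CC(=O)Cl | intermediate (not isolated)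
20 | 6-ethyl-4-hydroxy-5-methyl-2H-pyran-2-one | CCc1oc(=O)cc(O)c1C | intermediate
21 | 3-[(dimethylamino)methyl]-6-ethyl-4-hydroxy-5-methyl-2H-pyran-2-one | CCc1oc(=O)c(CN(C)C)c(O)c1C | intermediate (not isolated)
22 | 6-ethyl-5-methyl-3-methylidene-2H-pyran-2,4(3H)-dione | CCC1=C(C)C(=O)C(=C)C(=O)O1 | intermediate (not isolated)
23 | 3-({5,7-dihydroxy-2,2-dimethyl-8-[(2S)-2-methylbutanoyl]-2H-chromen-6-yl}methyl)-6-ethyl-4-hydroxy-5-methyl-2H-pyran-2-one | CCc1oc(=O)c(Cc2c(O)c3c(c(C(=O)[C@@H](C)CC)c2O)OC(C)(C)C=C3)c(O)c1C | target

**Step count**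

Total steps: 12. Longest linear sequence: 10 steps (steps 1 to 9 and step 12, from phloroglucinol); steps 10 and 11 form the pyranone branch.

**Steps most likely to fail**

Step 2. The lactone-deactivated ring may need enough heat with AlCl3 that the branched acyl carbon partly loses its configuration, and acylation at C6 or twice may compete. The fallback reverses the order of acylation and ring construction. It sets out from 1 and acid chloride 5 and comes back at 6. Phloroglucinol, which is symmetric and more reactive, would be acylated at room temperature (AlCl3, PhNO2) to (2S)-2-methyl-1-(2,4,6-trihydroxyphenyl)butan-1-one F1. The lactone ring would then be fused on with ethyl propiolate 2 and ZnCl2 as in step 1. Lactonisation can use either hydroxyl beside the new carbon, so 6 would have to be separated from its 6-acyl isomer.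

Step 6. Conjugate addition at C4, enolisation of the intermediate methyl ketone (stalling after one methyl), or ionisation of the benzylic silyl ether during the acid closure would each lower the return. The fallback builds C3 and C2 onto a salicylaldehyde instead of adding two methyls to the lactone. It sets out from 9 and comes back at 12. The C3=C4 bond of 9 would be cleaved (O3, CH2Cl2/MeOH, −78 °C; Me2S; then NaHCO3, aq. MeOH to hydrolyse the aryl glyoxylate) to 3-{(2S)-1-[(tert-butyldimethylsilyl)oxy]-2-methylbutyl}-2-hydroxy-4,6-bis(methoxymethoxy)benzaldehyde F2. Addition of 2-methylprop-1-enylmagnesium bromide (2.5 equiv, THF, 0 °C) would give 2-{(2S)-1-[(tert-butyldimethylsilyl)oxy]-2-methylbutyl}-6-(1-hydroxy-3-methylbut-2-en-1-yl)-3,5-bis(methoxymethoxy)phenol F3. This doubly activated alcohol should lose water on gentle warming or with a trace of pyridinium p-toluenesulfonate to the ortho-quinone methide, which electrocyclises to 12. The phenol oxygen is still the one marked by the lactone.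

Step 12. The methylidene dione 22 may be consumed by self-condensation or by O-alkylation before C6 of 15 attacks. The fallback exchanges the roles of the two partners. It sets out from 15 and 20 and comes back at 23. Chromene 15 would be aminomethylated at C6 with CH2=NMe2+ I− (CH2Cl2, rt) to (2S)-1-{6-[(dimethylamino)methyl]-5,7-dihydroxy-2,2-dimethyl-2H-chromen-8-yl}-2-methylbutan-1-one F4. Heating F4 with 20 in dioxane (90 °C) would expel dimethylamine and form the ortho-quinone methide of the chromene, which is trapped by the nucleophilic C3 of the pyranone.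

**Further compounds**

F1 | step 2 | (2S)-2-methyl-1-(2,4,6-trihydroxyphenyl)butan-1-one | CC[C@H](C)C(=O)c1c(O)cc(O)cc1O
F2 | step 6 | 3-{(2S)-1-[(tert-butyldimethylsilyl)oxy]-2-methylbutyl}-2-hydroxy-4,6-bis(methoxymethoxy)benzaldehyde | CC[C@H](C)C(O[Si](C)(C)C(C)(C)C)c1c(OCOC)cc(OCOC)c(C=O)c1O
F3 | step 6 | 2-{(2S)-1-[(tert-butyldimethylsilyl)oxy]-2-methylbutyl}-6-(1-hydroxy-3-methylbut-2-en-1-yl)-3,5-bis(methoxymethoxy)phenol | CC[C@H](C)C(O[Si](C)(C)C(C)(C)C)c1c(OCOC)cc(OCOC)c(C(O)C=C(C)C)c1O
F4 | step 12 | (2S)-1-{6-[(dimethylamino)methyl]-5,7-dihydroxy-2,2-dimethyl-2H-chromen-8-yl}-2-methylbutan-1-one | CC[C@H](C)C(=O)c1c(O)c(CN(C)C)c(O)c2C=CC(C)(C)Oc12
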